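Leftover starting material, intermediate and dormant form stand outside the asked share, which weighs target against isomer of the product, over-reaction product and side product.

    starting material + intermediate → side product (k1 = 0.14 /M/s)
    coupling partner + target → over-reaction product (k2 = 0.63 /M/s)
    starting material ⇌ dormant form (K3 = 5.5, k3 = 0.013 /s)
    intermediate ⇌ target (K4 = 0.83, k4 = 0.058 /s)
    starting material + coupling partner → intermediate + by-product (k5 = 0.96 /M/s)
    intermediate ⇌ isomer of the product (K6 = 2.3, k6 = 0.022 /s)

| flask | starting material | coupling partner | remark | time |
|---|---|---|---|---|
| autumn | 0.061 M | 1.30 equiv | a single well-mixed tank run continuously and read at steady state, 15 s in it on average |  |
| winter | 0.061 M | 1.30 equiv (fed, over 15.0 s) | all but coupling partner at the start; coupling partner goes in evenly over 15.0 s, the run ends at 15 s | 15 s |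
| midnight | 0.061 M | 1.30 equiv | a tube with plug flow, the mixed feed as stated, residence time 15 s | 15 s |
| dusk | 0.061 M | 1.30 equiv | a closed flask charged with all of it at once and left for 15 s | 15 s |

1. the set-up with the highest share of target in all that became target or isomer of the product or over-reaction product or side product, at the outlet or at the end ("none" if the first two lie within 2 percentage points) (autumn / winter / midnight / dusk / none)
2. share of target in all that became target or isomer of the product or over-reaction product or side product, at the outlet or at the end, autumn
3. share of target in all that became target or isomer of the product or over-reaction product or side product, at the outlet or at the end, winter
4. share of target in all that became target or isomer of the product or over-reaction product or side product, at the outlet or at the end, midnight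
5. share of target in all that became target or isomer of the product or over-reaction product or side product, at the outlet or at the end, dusk

- percent here means starting material units held: one side product counts as two
- the stated concentrations are those of everything mixed, before any reaction; amounts are the same in each set-up
- the feed brings no volume worth counting
- run time (winter): 15 s

Two extreme flasks can be solved in the head. In the first, the intermediate has just formed and meets its exits once: to target at 0.058 /s, to isomer of the product at 0.022 /s, and to side product at 0.008540 /s with c(starting material) as charged. One side product counts as two in the asked share, and with its exit weighted so, the target's part of these exits, the fresh share 59.7%, is the top of the scale. In the second, intermediate, target and isomer have come to equilibrium, and target against isomer goes as 0.83 to 2.3. This equilibrium share of 26.5%, lower than the fresh share, is the zero of the scale for runs stopped early: kinetic against thermodynamic control.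

The runs asked for, stopped at 15 s, are expected between them. In winter, the relaxation of intermediate and target has a half-life of 5.42 s, shorter than the run of 15 s, so the target is no longer fresh. The relaxation towards the isomer takes 22.0 s, longer than the run, so equilibrium is not reached either. In dusk, target has a half-life of 14 s against the coupling partner as charged, close to the run itself.

My own reckoning stops at an order. Midnight equals dusk, since a plug-flow tube is a closed flask in time. Winter stands higher, because coupling partner fed evenly has been present on average 7.50 s at the end, half of the run, so its products are younger. Autumn stands lowest, since the tank's spread of ages carries part of the outlet past 15 s.

The forecast gave 37% for autumn and 48%, 48% and 48% for winter, midnight and dusk. It called the slow feed “too close to the batch figure to separate at this precision” and answered none.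

The simulation gives 36.6% for autumn, 50.6% for winter, and 46.8% and 46.8% for midnight and dusk, so winter is best, by 3.8 percentage points, more than the margin of 2 points. Winter ends with 0.805% of over-reaction product, less than the 2.73% in dusk. Winter's share stands 9.1 points under its fresh share of 59.7%. A flask like winter but with 0.24 M of starting material has a fresh share of 39.4%, and it reads 31.9%.

(The constants used here come from no measurement; no experiment stands behind them.)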